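**Plan**

- Cuts: first O1''–C2'' of ring E, then C3–C3'' between a (2S)-flavanone and an aldol chain ring D–C4''(=O)–C3''–C2''(OH)–ring F, then C2–ring B and C2''–C3''.
- Forward: asymmetric arylation of a chromone (ring C, C2); aldol (rings D and F); silicon-tethered oxidative coupling of the two ketones (C3–C3''); ring E closed last; hydrogenolysis.
- Enabling feature: the hydroxyl of ring F is para to C2'', so the C2'' carbinol gives a para-quinone methide (as in the presumed biosynthetic dimerisation); the ring D hydroxyl on C8a'', ortho to the C4'' ketone, traps it in a 6-exo closure.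
- Stereochemistry: C2 from the arylation ligand, C2'' from a chiral phosphoric acid; C3 and C3'' are alpha to ketones and settle trans to C2 and C2'', so two catalyst-set centres fix all four.
- Lettering: rings A (benzo), C (pyranone), B (aryl) form the 7-hydroxy half; rings D (benzo), E (pyranone), F (aryl) form the 5,7-dihydroxy half, whose locants are doubly primed.

Key step: step 8

Assumption: the sense of induction of the two chiral catalysts (ligand in step 2, phosphoric acid in step 8) is taken by analogy with simpler substrates; the antipodal catalyst would be used if a trial run showed the opposite sense.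

**Route**

Step 1
Reactants: 1 7-hydroxy-4H-chromen-4-one
Product: 2 7-(benzyloxy)-4H-chromen-4-one
Conditions: benzyl bromide, K2CO3, acetone, 50 °C
Reagents that add atoms: benzyl bromide BrCc1ccccc1
Why: Williamson ether synthesis on the acidic 7-hydroxyl under carbonate conditions that leave the chromone ring closed.

Step 2
Reactants: 2 7-(benzyloxy)-4H-chromen-4-one; 3 4-(benzyloxy)phenylboronic acid
Product: 4 (2S)-7-(benzyloxy)-2-[4-(benzyloxy)phenyl]chroman-4-one
Conditions: Pd(OCOCF3)2 (5 mol%), (R)-4-tert-butyl-2-(pyridin-2-yl)-4,5-dihydro-1,3-oxazole (6 mol%), NH4PF6 (30 mol%), H2O (5 equiv), ClCH2CH2Cl, 60 °C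
Reagents that add atoms: none
Why: Asymmetric conjugate addition of an arylboronic acid to a chromone with a cationic divalent palladium pyridine-oxazoline catalyst should transfer ring B to the ligand-selected face of C2 (S), and water protonates the palladium enolate.

Step 3
Reactants: 5 1-[2,4-bis(benzyloxy)-6-hydroxyphenyl]ethanone; 6 4-(tert-butyldimethylsilyloxy)benzaldehyde
Product: 7 racemic 1-[2,4-bis(benzyloxy)-6-hydroxyphenyl]-3-hydroxy-3-[4-(tert-butyldimethylsilyloxy)phenyl]propan-1-one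
Conditions: LiN(i-Pr)2 (2.5 equiv), THF, −78 °C; then 6, −78 °C; aqueous NH4Cl
Reagents that add atoms: none
Why: Directed aldol addition of the phenoxide-enolate dianion of a 2'-hydroxyacetophenone to an aromatic aldehyde builds the ring D–C4''–C3''–C2''–ring F chain; no stereocontrol is sought because C2'' is set again in step 8.

Step 4
Reactants: 7 racemic aldol
Product: 8 racemic 1-[2,4-bis(benzyloxy)-6-(tert-butyldimethylsilyloxy)phenyl]-3-(tert-butyldimethylsilyloxy)-3-[4-(tert-butyldimethylsilyloxy)phenyl]propan-1-one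
Conditions: tert-butyldimethylsilyl chloride (3 equiv), imidazole, DMF, rt
Reagents that add atoms: tert-butyldimethylsilyl chloride CC(C)(C)[Si](C)(C)Cl
Why: Silyl ether formation masks the phenol and the carbinol, so the C3'' methylene is the only acidic site left for step 5.

Step 5
Reactants: 4 (2S)-flavanone; 8 racemic silylated aldol ketone
Product: 10 {[(2S)-7-(benzyloxy)-2-[4-(benzyloxy)phenyl]-2H-chromen-4-yl]oxy}{[(Z)-1-[2,4-bis(benzyloxy)-6-(tert-butyldimethylsilyloxy)phenyl]-3-(tert-butyldimethylsilyloxy)-3-[4-(tert-butyldimethylsilyloxy)phenyl]prop-1-en-1-yl]oxy}dimethylsilane (used crude), via chlorosilyl enol ether 9 (not isolated)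
Conditions: 4, LiN(i-Pr)2, THF, −78 °C, 10 min, transferred into Me2SiCl2 (5 equiv), −78 °C, excess silane removed in vacuo; then 8 pretreated with LiN(i-Pr)2 (THF, −78 °C), −78 °C to rt
Reagents that add atoms: dichlorodimethylsilane C[Si](C)(Cl)Cl
Why: Each ketone has one enolisable carbon (C3 of 4, C3'' of 8), so two successive O-silylations on one dichlorosilane join them regiospecifically as an unsymmetrical silyl bis-enol ether; quenching the flavanone enolate within minutes at −78 °C forestalls beta-elimination of the ring C phenoxide, so C2 is kept.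

Step 6
Reactants: 10 silyl bis-enol ether
Product: 11 (2S,3R)-7-(benzyloxy)-2-[4-(benzyloxy)phenyl]-3-{1-[2,4-bis(benzyloxy)-6-(tert-butyldimethylsilyloxy)phenyl]-3-(tert-butyldimethylsilyloxy)-3-[4-(tert-butyldimethylsilyloxy)phenyl]-1-oxopropan-2-yl}chroman-4-one (epimer mixture at C3'' and C2'')
Conditions: (NH4)2Ce(NO3)6 (2.2 equiv), NaHCO3 (4.4 equiv), MeCN–EtCN, −10 °C
Reagents that add atoms: none
Why: Silicon-tethered oxidative enolate cross-coupling, in which tetravalent cerium oxidises the electron-rich chromene enol ether to a radical cation that the tethered enol ether captures, so only the cross product should form; the C3–C3'' bond forms anti to ring B (C3 R, trans to C2), and the C3''/C2'' mixture is erased in step 8.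

Step 7
Reactants: 11 silylated 1,4-diketone
Product: 12 (2S,3R)-7-(benzyloxy)-2-[4-(benzyloxy)phenyl]-3-{1-[2,4-bis(benzyloxy)-6-hydroxyphenyl]-3-hydroxy-3-(4-hydroxyphenyl)-1-oxopropan-2-yl}chroman-4-one (epimer mixture at C3'' and C2'')
Conditions: Bu4NF (3.5 equiv), AcOH (3.5 equiv), THF, 0 °C to rt
Reagents that add atoms: none
Why: Fluoride cleavage of the two aryl silyl ethers and the benzylic silyl ether, buffered with acetic acid so that the beta-hydroxy ketone neither undergoes retro-aldol cleavage nor cyclises without the catalyst; benzyl ethers are untouched.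

Step 8
Reactants: 12 ring-opened precursor
Product: 14 (2S,3R)-7-(benzyloxy)-2-[4-(benzyloxy)phenyl]-3-[(2S,3R)-5,7-bis(benzyloxy)-2-(4-hydroxyphenyl)-4-oxochroman-3-yl]chroman-4-one, via para-quinone methide 13 (not isolated)
Conditions: (R)-3,3'-bis(2,4,6-triisopropylphenyl)-1,1'-binaphthalene-2,2'-diyl hydrogen phosphate (10 mol%), 4 Å molecular sieves, CH2Cl2, 0 °C to rt
Reagents that add atoms: none
Why: Proposed new method: the phosphoric acid should ionise the C2'' carbinol, which is para-hydroxybenzylic through ring F, to para-quinone methide 13; this equilibrates with its 4-hydroxychalcone tautomer, so the configurations at C2'' and C3'' of 12 are erased before the ortho hydroxyl of ring D adds to C2'' (oxa-1,6-addition) and forms the O1''–C2'' bond. The closest known reaction type is the chiral phosphoric acid-catalysed enantioselective 1,6-addition of nucleophiles to para-quinone methides generated in situ from para-hydroxybenzyl alcohols, and the event copies the chalcone-to-flavanone closure and the quinone methide trapping of the presumed biosynthesis. Ring E closes in the 6-exo-trig mode, the methide double bond lying outside the new ring. C2'' (S) is set by the catalyst, whose phosphate bridges the quinone methide carbonyl and the attacking phenol and exposes one face of the methide; C3'' (R) is set by the substrate, because the transition state with C3''–H eclipsing the methide (least allylic strain) places ring F and the flavanonyl group trans, and any cis isomer should drift to the trans-diequatorial product by acid-mediated enolisation. The step needs O-attack over C-attack and catalyst control over the resident C2/C3 centres: both positions of ring D ortho to the ketone carry oxygen, the six-membered O-closure is intramolecular, and the benzyl ethers on rings A, B and D keep those rings from forming quinone methides, so C2 is not opened.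

Step 9
Reactants: 14 tetra-O-benzyl biflavanone
Product: 15 (2S,3R)-7-hydroxy-2-(4-hydroxyphenyl)-3-[(2S,3R)-5,7-dihydroxy-2-(4-hydroxyphenyl)-4-oxochroman-3-yl]chroman-4-one (target)
Conditions: H2 (1 atm), palladium on carbon (10 wt% Pd), EtOAc–MeOH, rt
Reagents that add atoms: none
Why: Catalytic hydrogenolysis of the four benzyl ethers under neutral conditions, where the cyclic aryl benzylic ethers at C2 and C2'' are cleaved much more slowly and no acid or base is present to enolise C3/C3'' or open a pyranone.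

**Compound list**

1 | 7-hydroxy-4H-chromen-4-one | O=c1ccoc2cc(O)ccc12 | starting material
2 | 7-(benzyloxy)-4H-chromen-4-one | O=c1ccoc2cc(OCc3ccccc3)ccc12 | intermediate
3 | 4-(benzyloxy)phenylboronic acid | OB(O)c1ccc(OCc2ccccc2)cc1 | starting material
4 | (2S)-7-(benzyloxy)-2-[4-(benzyloxy)phenyl]chroman-4-one | O=C1c2ccc(OCc3ccccc3)cc2O[C@H](c2ccc(OCc3ccccc3)cc2)C1 | intermediate
5 | 1-[2,4-bis(benzyloxy)-6-hydroxyphenyl]ethanone | CC(=O)c1c(O)cc(OCc2ccccc2)cc1OCc1ccccc1 | starting material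
6 | 4-(tert-butyldimethylsilyloxy)benzaldehyde | O=Cc1ccc(O[Si](C)(C)C(C)(C)C)cc1 | starting material
7 | racemic 1-[2,4-bis(benzyloxy)-6-hydroxyphenyl]-3-hydroxy-3-[4-(tert-butyldimethylsilyloxy)phenyl]propan-1-one | O=C(CC(O)c1ccc(O[Si](C)(C)C(C)(C)C)cc1)c1c(O)cc(OCc2ccccc2)cc1OCc1ccccc1 | intermediate
8 | racemic 1-[2,4-bis(benzyloxy)-6-(tert-butyldimethylsilyloxy)phenyl]-3-(tert-butyldimethylsilyloxy)-3-[4-(tert-butyldimethylsilyloxy)phenyl]propan-1-one | O=C(CC(O[Si](C)(C)C(C)(C)C)c1ccc(O[Si](C)(C)C(C)(C)C)cc1)c1c(O[Si](C)(C)C(C)(C)C)cc(OCc2ccccc2)cc1OCc1ccccc1 | intermediate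
9 | (2S)-7-(benzyloxy)-2-[4-(benzyloxy)phenyl]-4-[chloro(dimethyl)silyloxy]-2H-chromene (not isolated) | C[Si](C)(Cl)OC1=C[C@@H](c2ccc(OCc3ccccc3)cc2)Oc2cc(OCc3ccccc3)ccc12 | intermediate
10 | unsymmetrical dimethylsilyl bis-enol ether of 4 and 8 (chromen-4-yloxy and (Z)-prop-1-en-1-yloxy groups on one SiMe2, epimer mixture at C2'') | C[Si](C)(OC1=C[C@@H](c2ccc(OCc3ccccc3)cc2)Oc2cc(OCc3ccccc3)ccc12)O/C(=C\C(O[Si](C)(C)C(C)(C)C)c1ccc(O[Si](C)(C)C(C)(C)C)cc1)c1c(O[Si](C)(C)C(C)(C)C)cc(OCc2ccccc2)cc1OCc1ccccc1 | intermediate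
11 | (2S,3R)-7-(benzyloxy)-2-[4-(benzyloxy)phenyl]-3-{1-[2,4-bis(benzyloxy)-6-(tert-butyldimethylsilyloxy)phenyl]-3-(tert-butyldimethylsilyloxy)-3-[4-(tert-butyldimethylsilyloxy)phenyl]-1-oxopropan-2-yl}chroman-4-one (epimer mixture at C3'' and C2'') | O=C1c2ccc(OCc3ccccc3)cc2O[C@H](c2ccc(OCc3ccccc3)cc2)[C@H]1C(C(O[Si](C)(C)C(C)(C)C)c1ccc(O[Si](C)(C)C(C)(C)C)cc1)C(=O)c1c(O[Si](C)(C)C(C)(C)C)cc(OCc2ccccc2)cc1OCc1ccccc1 | intermediate
12 | (2S,3R)-7-(benzyloxy)-2-[4-(benzyloxy)phenyl]-3-{1-[2,4-bis(benzyloxy)-6-hydroxyphenyl]-3-hydroxy-3-(4-hydroxyphenyl)-1-oxopropan-2-yl}chroman-4-one (epimer mixture at C3'' and C2'') | O=C1c2ccc(OCc3ccccc3)cc2O[C@H](c2ccc(OCc3ccccc3)cc2)[C@H]1C(C(O)c1ccc(O)cc1)C(=O)c1c(O)cc(OCc2ccccc2)cc1OCc1ccccc1 | intermediate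
13 | para-quinone methide: (2S,3R)-7-(benzyloxy)-2-[4-(benzyloxy)phenyl]-3-{1-[2,4-bis(benzyloxy)-6-hydroxyphenyl]-1-oxo-3-(4-oxocyclohexa-2,5-dien-1-ylidene)propan-2-yl}chroman-4-one (not isolated) | O=C1c2ccc(OCc3ccccc3)cc2O[C@H](c2ccc(OCc3ccccc3)cc2)[C@H]1C(C=C1C=CC(=O)C=C1)C(=O)c1c(O)cc(OCc2ccccc2)cc1OCc1ccccc1 | intermediate
14 | (2S,3R)-7-(benzyloxy)-2-[4-(benzyloxy)phenyl]-3-[(2S,3R)-5,7-bis(benzyloxy)-2-(4-hydroxyphenyl)-4-oxochroman-3-yl]chroman-4-one | O=C1c2ccc(OCc3ccccc3)cc2O[C@H](c2ccc(OCc3ccccc3)cc2)[C@H]1[C@H]1C(=O)c2c(OCc3ccccc3)cc(OCc3ccccc3)cc2O[C@@H]1c1ccc(O)cc1 | intermediate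
15 | (2S,3R)-7-hydroxy-2-(4-hydroxyphenyl)-3-[(2S,3R)-5,7-dihydroxy-2-(4-hydroxyphenyl)-4-oxochroman-3-yl]chroman-4-one | O=C1c2ccc(O)cc2O[C@H](c2ccc(O)cc2)[C@H]1[C@H]1C(=O)c2c(O)cc(O)cc2O[C@@H]1c1ccc(O)cc1 | target

**Step count and risks**

Total steps: 9. Longest linear sequence: 7 steps (steps 1, 2, 5, 6, 7, 8, 9, or equally steps 3 to 9).

Most likely to fail, step 8: facial control at C2'' may be insufficient if the resident C2/C3 centres oppose the catalyst, or closure may run without the catalyst. The fallback sets out from compound 4 and comes back at compound 15, closing ring E early by known chemistry. Commercial 5,7-dihydroxy-4H-chromen-4-one is benzylated (benzyl bromide, K2CO3, DMF, 60 °C) to 5,7-bis(benzyloxy)-4H-chromen-4-one F1. F1 is arylated with 3 under the conditions of step 2 to (2S)-5,7-bis(benzyloxy)-2-[4-(benzyloxy)phenyl]chroman-4-one F2. Chlorosilyl enol ether 9, made from 4 as in step 5, is joined to the lithium enolate of F2 to give the dimethylsilyl bis-enol ether of the two flavanones F3. Oxidation with (NH4)2Ce(NO3)6 as in step 6 should form C3–C3'' anti to the aryl group of each ring and give the penta-O-benzyl ether of the target F4. Hydrogenolysis as in step 9 gives 15.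

Second, step 6: tetravalent cerium may over-oxidise the electron-rich alkoxyarene rings, or the benzylic silyloxy group may ionise, or the tether may be lost before the C–C bond forms. The fallback sets out from compounds 4 and 5 and comes back at compound 12, using enolate alkylation and a later aldol. Compound 5 is silylated (tert-butyldimethylsilyl chloride, imidazole, DMF) to 1-[2,4-bis(benzyloxy)-6-(tert-butyldimethylsilyloxy)phenyl]ethanone F5. F5 is converted (LiN(SiMe3)2, Me3SiCl, THF, −78 °C) into its trimethylsilyl enol ether F6 and brominated with N-bromosuccinimide to 2-bromo-1-[2,4-bis(benzyloxy)-6-(tert-butyldimethylsilyloxy)phenyl]ethanone F7. The lithium enolate of 4 (LiN(SiMe3)2, THF, −78 °C) is alkylated by F7 anti to ring B to give the trans 1,4-diketone F8. Kinetic deprotonation of F8 at its only methylene (C3'') and addition of aldehyde 6 gives the aldol F9. Desilylation as in step 7 gives 12.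

Third, step 5: the flavanone enolate may undergo beta-elimination (opening of ring C, erosion of C2), the ortho silyl group of 8 may migrate to the enolate oxygen, or the second silylation at the hindered enolate may stay incomplete. The fallback sets out from compounds 4 and 8 and comes back at compound 11, using an untethered oxidative cross-coupling of enol silanes made without free enolates. Soft enolisation (Me3SiOSO2CF3, Et3N, CH2Cl2, 0 °C) converts 4 into (2S)-7-(benzyloxy)-2-[4-(benzyloxy)phenyl]-4-(trimethylsilyloxy)-2H-chromene F10 and 8 into its (Z)-trimethylsilyl enol ether F11. Oxidation of F10 with (NH4)2Ce(NO3)6 and NaHCO3 in MeCN at −10 °C in the presence of excess F11 should give 11.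

**Further compounds**

F1 | step 8 | 5,7-bis(benzyloxy)-4H-chromen-4-one | O=c1ccoc2cc(OCc3ccccc3)cc(OCc3ccccc3)c12
F2 | step 8 | (2S)-5,7-bis(benzyloxy)-2-[4-(benzyloxy)phenyl]chroman-4-one | O=C1c2c(OCc3ccccc3)cc(OCc3ccccc3)cc2O[C@H](c2ccc(OCc3ccccc3)cc2)C1
F3 | step 8 | dimethylsilyl bis-enol ether of 4 and F2 | C[Si](C)(OC1=C[C@@H](c2ccc(OCc3ccccc3)cc2)Oc2cc(OCc3ccccc3)ccc12)OC1=C[C@@H](c2ccc(OCc3ccccc3)cc2)Oc2cc(OCc3ccccc3)cc(OCc3ccccc3)c12
F4 | step 8 | (2S,3R)-7-(benzyloxy)-2-[4-(benzyloxy)phenyl]-3-[(2S,3R)-5,7-bis(benzyloxy)-2-[4-(benzyloxy)phenyl]-4-oxochroman-3-yl]chroman-4-one | O=C1c2ccc(OCc3ccccc3)cc2O[C@H](c2ccc(OCc3ccccc3)cc2)[C@H]1[C@H]1C(=O)c2c(OCc3ccccc3)cc(OCc3ccccc3)cc2O[C@@H]1c1ccc(OCc2ccccc2)cc1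
F5 | step 6 | 1-[2,4-bis(benzyloxy)-6-(tert-butyldimethylsilyloxy)phenyl]ethanone | CC(=O)c1c(O[Si](C)(C)C(C)(C)C)cc(OCc2ccccc2)cc1OCc1ccccc1
F6 | step 6 | {1-[2,4-bis(benzyloxy)-6-(tert-butyldimethylsilyloxy)phenyl]ethenyloxy}trimethylsilane | C=C(O[Si](C)(C)C)c1c(O[Si](C)(C)C(C)(C)C)cc(OCc2ccccc2)cc1OCc1ccccc1
F7 | step 6 | 2-bromo-1-[2,4-bis(benzyloxy)-6-(tert-butyldimethylsilyloxy)phenyl]ethanone | O=C(CBr)c1c(O[Si](C)(C)C(C)(C)C)cc(OCc2ccccc2)cc1OCc1ccccc1
F8 | step 6 | (2S,3R)-7-(benzyloxy)-2-[4-(benzyloxy)phenyl]-3-{2-[2,4-bis(benzyloxy)-6-(tert-butyldimethylsilyloxy)phenyl]-2-oxoethyl}chroman-4-one | O=C1c2ccc(OCc3ccccc3)cc2O[C@H](c2ccc(OCc3ccccc3)cc2)[C@H]1CC(=O)c1c(O[Si](C)(C)C(C)(C)C)cc(OCc2ccccc2)cc1OCc1ccccc1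
F9 | step 6 | (2S,3R)-7-(benzyloxy)-2-[4-(benzyloxy)phenyl]-3-{1-[2,4-bis(benzyloxy)-6-(tert-butyldimethylsilyloxy)phenyl]-3-hydroxy-3-[4-(tert-butyldimethylsilyloxy)phenyl]-1-oxopropan-2-yl}chroman-4-one (epimer mixture at C3'' and C2'') | O=C1c2ccc(OCc3ccccc3)cc2O[C@H](c2ccc(OCc3ccccc3)cc2)[C@H]1C(C(O)c1ccc(O[Si](C)(C)C(C)(C)C)cc1)C(=O)c1c(O[Si](C)(C)C(C)(C)C)cc(OCc2ccccc2)cc1OCc1ccccc1
F10 | step 5 | (2S)-7-(benzyloxy)-2-[4-(benzyloxy)phenyl]-4-(trimethylsilyloxy)-2H-chromene | C[Si](C)(C)OC1=C[C@@H](c2ccc(OCc3ccccc3)cc2)Oc2cc(OCc3ccccc3)ccc12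
F11 | step 5 | (Z)-trimethylsilyl enol ether of 8 | C[Si](C)(C)O/C(=C\C(O[Si](C)(C)C(C)(C)C)c1ccc(O[Si](C)(C)C(C)(C)C)cc1)c1c(O[Si](C)(C)C(C)(C)C)cc(OCc2ccccc2)cc1OCc1ccccc1
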